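**Plan**
- Retrosynthetic cuts, in order: the S–O bond of the 3-sulfate; the C3–O bond (3-OH from the C2=C3 bond); the C5–O bond (from C5–F); both bonds of O1 (O1–C2 and O1–C8a); the C4–C3 bond (acid chloride plus terminal alkyne); the alkyne carbon (from the aldehyde of vanillin).
- Enabling feature: O1 joins C8a of ring A to C2, and ring A carries oxygen on both carbons ortho to the C4 acyl carbon (C8a–O1 and C5–OH). A 2,6-difluoroaryl ynone can therefore receive both oxygens as nucleophiles.
- Forward: the ring B alkyne (from vanillin) and the ring A acid chloride are joined to an ynone. Ring C then closes around a water-derived oxygen. The surviving fluorine is exchanged for benzyloxy, C3 is hydroxylated and sulfated, and both benzyl groups are removed last.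
- Stereochemistry: the target has no stereocentre. The only stereogenic intermediate is a racemic cis-epoxide that is formed and consumed within step 7.

Key step: step 5

Assumption: the target is drawn as the free hydrogen sulfate, so the sulfate monoester is carried as its sodium salt and protonated only in the last operation of step 9.

**Route**

Step 1
Reactants: 1 vanillin
Product: 2 4-(benzyloxy)-3-methoxybenzaldehyde
Conditions: BnBr, K2CO3, DMF, 60 °C
Reagents that add atoms: benzyl bromide, BrCc1ccccc1
Why: Williamson etherification of the phenoxide with a benzylic bromide should be clean, since carbonate leaves the non-enolisable aldehyde untouched.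

Step 2
Reactants: 2 4-(benzyloxy)-3-methoxybenzaldehyde; 3 dimethyl (1-diazo-2-oxopropyl)phosphonate (Ohira–Bestmann reagent)
Product: 4 1-(benzyloxy)-4-ethynyl-2-methoxybenzene
Conditions: K2CO3, MeOH–THF, 0 °C → rt
Reagents that add atoms: dimethyl (1-diazo-2-oxopropyl)phosphonate (3), COP(=O)(OC)C(=[N+]=[N-])C(C)=O
Why: Seyferth–Gilbert homologation in its Ohira–Bestmann form, in which methanolysis of 3 releases the diazomethylphosphonate anion that olefinates the aryl aldehyde and, after loss of N2 and a 1,2-hydrogen shift, should deliver the terminal alkyne without disturbing the benzyl ether.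

Step 3
Reactants: 5 2,6-difluoro-4-methoxybenzoic acid
Product: 6 2,6-difluoro-4-methoxybenzoyl chloride
Conditions: (COCl)2, DMF (cat.), CH2Cl2, 0 °C → rt; evaporate, use crude
Reagents that add atoms: oxalyl chloride, O=C(Cl)C(=O)Cl
Why: Acid chloride formation through the Vilsmeier-type chloroiminium species gives only gaseous by-products, and the aryl fluorides and methyl ether are inert to it.

Step 4
Reactants: 6 2,6-difluoro-4-methoxybenzoyl chloride; 4 1-(benzyloxy)-4-ethynyl-2-methoxybenzene
Product: 7 3-[4-(benzyloxy)-3-methoxyphenyl]-1-(2,6-difluoro-4-methoxyphenyl)prop-2-yn-1-one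
Conditions: PdCl2(PPh3)2 (2 mol %), CuI (4 mol %), Et3N (1.5 equiv), THF, rt, argon
Reagents that add atoms: none
Why: Acyl Sonogashira coupling, in which the copper acetylide of 4 transmetalates to the acylpalladium chloride formed by oxidative addition of 6 to zerovalent palladium and reductive elimination gives the ynone; the acid chloride has no α-hydrogen, so ketene formation is excluded.

Step 5
Reactants: 7 3-[4-(benzyloxy)-3-methoxyphenyl]-1-(2,6-difluoro-4-methoxyphenyl)prop-2-yn-1-one; 8 water
Product: 10 2-[4-(benzyloxy)-3-methoxyphenyl]-5-fluoro-7-methoxy-4H-chromen-4-one, via 1,3-diketone potassium enolate 9 (not isolated)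
Conditions: KOH (1.2 equiv), H2O (5 equiv), DMSO, rt → 70 °C
Reagents that add atoms: water (8), O, delivered as hydroxide by KOH, [K+].[OH-]
Why: Hydroxide adds to the alkyne carbon β to the ketone of 7 (oxa-Michael addition, forming O1–C2), the β-hydroxy enone is deprotonated to the chelated Z-enolate 9, and on warming its new oxygen attacks a fluorine-bearing carbon ortho to the ketone to give a Meisenheimer anion that expels fluoride (forming O1–C8a). The closest known reaction type is the tandem conjugate addition/intramolecular SNAr of ortho-fluoroaryl ynones with amines, sulfide or hydroxide, together with the base-mediated cyclisation of 2-fluorophenyl 1,3-diketones to flavones. Ring C closes as a six-membered ring by addition–elimination of the enolate oxygen on the arene carbon (formally 6-exo-trig on the C8a=C8 π bond), the C4 ketone stabilising the anionic intermediate. No stereocentre is formed. The step needs β-addition instead of attack at the carbonyl or at C–F, which the two flanking fluorines (a shielded, twisted carbonyl) and the faster addition to the polarised triple bond should secure; it also needs cyclisation at one site only, which holds because the new oxygen is the only enolate atom that can reach ring A through a six-membered transition state and the two fluorines are equivalent. Keeping KOH near one equivalent stores the hydroxide as enolate 9 before heating, so the surviving fluorine (the future C5 substituent) and the pyranone are not exposed to excess base.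

Step 6
Reactants: 10 2-[4-(benzyloxy)-3-methoxyphenyl]-5-fluoro-7-methoxy-4H-chromen-4-one
Product: 11 5-(benzyloxy)-2-[4-(benzyloxy)-3-methoxyphenyl]-7-methoxy-4H-chromen-4-one
Conditions: BnOH (1.3 equiv), NaH (1.25 equiv), THF–DMF, 0 °C → rt
Reagents that add atoms: benzyl alcohol, OCc1ccccc1 (used as its sodium alkoxide)
Why: Nucleophilic aromatic substitution by addition–elimination, in which the C5 fluorine sits ortho to the carbonyl-bearing C4a so the Meisenheimer anion is delocalised into the C4 carbonyl and fluoride loss is irreversible, whereas addition of the alkoxide at C2 is reversible under anhydrous conditions.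

Step 7
Reactants: 11 5-(benzyloxy)-2-[4-(benzyloxy)-3-methoxyphenyl]-7-methoxy-4H-chromen-4-one
Product: 13 5-(benzyloxy)-2-[4-(benzyloxy)-3-methoxyphenyl]-3-hydroxy-7-methoxy-4H-chromen-4-one (5,4'-di-O-benzylrhamnazin), via racemic 2,3-epoxyflavanone 12 (not isolated)
Conditions: DMDO (ca. 0.07 M in acetone, 3 equiv), CH2Cl2, 0 °C → rt, dark; evaporate; then p-TsOH·H2O (0.1 equiv), CH2Cl2, rt
Reagents that add atoms: dimethyldioxirane, CC1(C)OO1
Why: Dioxirane epoxidation of the vinylogous-ester C2=C3 bond followed by acid-catalysed epoxide opening at C2 (cation stabilised by O1 and ring B) and loss of H3 should give the 3-hydroxyflavone, and the two stereocentres of racemic 12 are erased in the same step.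

Step 8
Reactants: 13 5-(benzyloxy)-2-[4-(benzyloxy)-3-methoxyphenyl]-3-hydroxy-7-methoxy-4H-chromen-4-one
Product: 14 sodium 5-(benzyloxy)-2-[4-(benzyloxy)-3-methoxyphenyl]-7-methoxy-4-oxo-4H-chromen-3-yl sulfate
Conditions: SO3·pyridine (4 equiv), pyridine, 50 °C; then aq NaHCO3; reversed-phase (C18) chromatography to remove pyridine
Reagents that add atoms: sulfur trioxide–pyridine complex, O=S(=O)([O-])[n+]1ccccc1; NaHCO3 (sodium hydrogen carbonate), [Na+].OC([O-])=O
Why: O-Sulfation by sulfur trioxide transfer from SO3·pyridine can only occur at the 3-hydroxyl, the one free OH in 13, and the monoester is trapped as its stable sodium salt on NaHCO3 work-up.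

Step 9
Reactants: 14 sodium 5-(benzyloxy)-2-[4-(benzyloxy)-3-methoxyphenyl]-7-methoxy-4-oxo-4H-chromen-3-yl sulfate
Product: 16 rhamnazin 3-O-sulfate (5-hydroxy-2-(4-hydroxy-3-methoxyphenyl)-7-methoxy-4-oxo-4H-chromen-3-yl hydrogen sulfate), via sodium rhamnazin 3-O-sulfate 15 (not isolated)
Conditions: H2 (1 atm), 10% Pd/C, MeOH–THF (1:1), rt; filter; then 1 M aq HCl to pH ≈ 2, 0 °C; C18 cartridge (H2O wash, MeOH elution), lyophilise
Reagents that add atoms: none
Why: Heterogeneous hydrogenolysis on Pd/C should cleave both benzyl aryl ethers while leaving the sulfate monoester, the methyl ethers and the tetrasubstituted C2=C3 bond intact, and cold dilute acid then protonates the sulfate salt.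

**Compound list**

1 | vanillin (4-hydroxy-3-methoxybenzaldehyde) | COc1cc(C=O)ccc1O | starting material
2 | 4-(benzyloxy)-3-methoxybenzaldehyde | COc1cc(C=O)ccc1OCc1ccccc1 | intermediate
3 | dimethyl (1-diazo-2-oxopropyl)phosphonate (Ohira–Bestmann reagent) | COP(=O)(OC)C(=[N+]=[N-])C(C)=O | starting material
4 | 1-(benzyloxy)-4-ethynyl-2-methoxybenzene | COc1cc(C#C)ccc1OCc1ccccc1 | intermediate
5 | 2,6-difluoro-4-methoxybenzoic acid | COc1cc(F)c(C(=O)O)c(F)c1 | starting material
6 | 2,6-difluoro-4-methoxybenzoyl chloride | COc1cc(F)c(C(Cl)=O)c(F)c1 | intermediate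
7 | 3-[4-(benzyloxy)-3-methoxyphenyl]-1-(2,6-difluoro-4-methoxyphenyl)prop-2-yn-1-one | COc1cc(F)c(C(=O)C#Cc2ccc(OCc3ccccc3)c(OC)c2)c(F)c1 | intermediate
8 | water | O | starting material
9 | potassium (Z)-1-[4-(benzyloxy)-3-methoxyphenyl]-3-(2,6-difluoro-4-methoxyphenyl)-3-oxoprop-1-en-1-olate | COc1cc(F)c(C(=O)/C=C(\[O-])c2ccc(OCc3ccccc3)c(OC)c2)c(F)c1.[K+] | intermediate (not isolated)
10 | 2-[4-(benzyloxy)-3-methoxyphenyl]-5-fluoro-7-methoxy-4H-chromen-4-one | COc1cc(F)c2c(=O)cc(-c3ccc(OCc4ccccc4)c(OC)c3)oc2c1 | intermediate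
11 | 5-(benzyloxy)-2-[4-(benzyloxy)-3-methoxyphenyl]-7-methoxy-4H-chromen-4-one | COc1cc(OCc2ccccc2)c2c(=O)cc(-c3ccc(OCc4ccccc4)c(OC)c3)oc2c1 | intermediate
12 | racemic cis-fused 5-(benzyloxy)-2-[4-(benzyloxy)-3-methoxyphenyl]-2,3-epoxy-7-methoxy-2,3-dihydro-4H-chromen-4-one (flavone numbering; the 2S,3R enantiomer is drawn) | O=C1c2c(OCc3ccccc3)cc(OC)cc2O[C@]2(c3ccc(OCc4ccccc4)c(OC)c3)O[C@H]12 | intermediate (not isolated)
13 | 5-(benzyloxy)-2-[4-(benzyloxy)-3-methoxyphenyl]-3-hydroxy-7-methoxy-4H-chromen-4-one | COc1cc(OCc2ccccc2)c2c(=O)c(O)c(-c3ccc(OCc4ccccc4)c(OC)c3)oc2c1 | intermediate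
14 | sodium 5-(benzyloxy)-2-[4-(benzyloxy)-3-methoxyphenyl]-7-methoxy-4-oxo-4H-chromen-3-yl sulfate | COc1cc(OCc2ccccc2)c2c(=O)c(OS(=O)(=O)[O-])c(-c3ccc(OCc4ccccc4)c(OC)c3)oc2c1.[Na+] | intermediate
15 | sodium 5-hydroxy-2-(4-hydroxy-3-methoxyphenyl)-7-methoxy-4-oxo-4H-chromen-3-yl sulfate | COc1cc(O)c2c(=O)c(OS(=O)(=O)[O-])c(-c3ccc(O)c(OC)c3)oc2c1.[Na+] | intermediate (not isolated)
16 | rhamnazin 3-O-sulfate | COc1cc(O)c2c(=O)c(OS(=O)(=O)O)c(-c3ccc(O)c(OC)c3)oc2c1 | target

**Step count**

Total steps: 9. Longest linear sequence: 8 steps (1, 2, 4, 5, 6, 7, 8, 9 from vanillin); the ring A branch enters through step 3.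

**Steps most likely to fail**

1. Step 5. Hydroxide may attack the ketone carbonyl and cleave the ynone, the diketone enolate may undergo retro-Claisen cleavage, or hydroxide may displace a fluoride before the ring has closed. Fallback, setting out from 7 and returning at 10: the oxygen is delivered in separate stages. Diethylamine in EtOH at rt should add to 7 to give the enaminone (E)-3-[4-(benzyloxy)-3-methoxyphenyl]-3-(diethylamino)-1-(2,6-difluoro-4-methoxyphenyl)prop-2-en-1-one F1. Hydrolysis with 1 M aq HCl in THF at rt should give the neutral 1,3-diketone 1-[4-(benzyloxy)-3-methoxyphenyl]-3-(2,6-difluoro-4-methoxyphenyl)propane-1,3-dione F2. K2CO3 in DMF at 80 °C then closes the ring through enolate 9 to give 10, with no free hydroxide present during the SNAr stage.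

2. Step 6. Benzyl oxide may add at C2 and open the pyranone, or fluoride displacement may be too slow to compete with decomposition by the strongly basic alkoxide. Fallback, setting out from 10 and returning at 11: a weakly basic α-effect nucleophile is used as a hydroxide equivalent. (E)-Benzaldoxime with K2CO3 in DMSO at 70 °C should displace fluoride to give the O-aryl oxime (E)-benzaldehyde O-{2-[4-(benzyloxy)-3-methoxyphenyl]-7-methoxy-4-oxo-4H-chromen-5-yl}oxime F3. Under the same conditions this fragments, with loss of benzonitrile, to 2-[4-(benzyloxy)-3-methoxyphenyl]-5-hydroxy-7-methoxy-4H-chromen-4-one F4. O-Benzylation of the hydrogen-bonded 5-hydroxyl with BnBr and K2CO3 in DMF at 70 °C then gives 11.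

3. Step 7. The dioxirane may oxidise benzylic C–H bonds or the electron-rich arenes in competition with the C2=C3 bond, or epoxidation may stall before conversion is complete. Fallback, setting out from 11 and returning at 13: the oxygen is introduced by C3 metalation instead of alkene oxidation. LiN(iPr)2 in THF at −78 °C should deprotonate C3 to give 5-(benzyloxy)-2-[4-(benzyloxy)-3-methoxyphenyl]-3-lithio-7-methoxy-4H-chromen-4-one F5. Trapping with B(OMe)3 gives dimethyl {5-(benzyloxy)-2-[4-(benzyloxy)-3-methoxyphenyl]-7-methoxy-4-oxo-4H-chromen-3-yl}boronate F6. Oxidation of the C–B bond with H2O2 in AcOH at 0 °C then gives 13.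

**Further compounds**

F1 | step 5 | (E)-3-[4-(benzyloxy)-3-methoxyphenyl]-3-(diethylamino)-1-(2,6-difluoro-4-methoxyphenyl)prop-2-en-1-one | CCN(CC)/C(=C/C(=O)c1c(F)cc(OC)cc1F)c1ccc(OCc2ccccc2)c(OC)c1
F2 | step 5 | 1-[4-(benzyloxy)-3-methoxyphenyl]-3-(2,6-difluoro-4-methoxyphenyl)propane-1,3-dione | COc1cc(F)c(C(=O)CC(=O)c2ccc(OCc3ccccc3)c(OC)c2)c(F)c1
F3 | step 6 | (E)-benzaldehyde O-{2-[4-(benzyloxy)-3-methoxyphenyl]-7-methoxy-4-oxo-4H-chromen-5-yl}oxime | COc1cc(O/N=C/c2ccccc2)c2c(=O)cc(-c3ccc(OCc4ccccc4)c(OC)c3)oc2c1
F4 | step 6 | 2-[4-(benzyloxy)-3-methoxyphenyl]-5-hydroxy-7-methoxy-4H-chromen-4-one | COc1cc(O)c2c(=O)cc(-c3ccc(OCc4ccccc4)c(OC)c3)oc2c1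
F5 | step 7 | 5-(benzyloxy)-2-[4-(benzyloxy)-3-methoxyphenyl]-3-lithio-7-methoxy-4H-chromen-4-one | COc1cc(OCc2ccccc2)c2c(=O)c([Li])c(-c3ccc(OCc4ccccc4)c(OC)c3)oc2c1
F6 | step 7 | dimethyl {5-(benzyloxy)-2-[4-(benzyloxy)-3-methoxyphenyl]-7-methoxy-4-oxo-4H-chromen-3-yl}boronate | COB(OC)c1c(-c2ccc(OCc3ccccc3)c(OC)c2)oc2cc(OC)cc(OCc3ccccc3)c2c1=O
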